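**Route to 7-acetoxy-7,8-dihydroiodovulone I: C12–O bond by enantioconvergent α′-hydroxylation, then chelate-controlled aldol**

Assumption: (Z)-oct-2-en-1-ol is bought as the pure Z isomer, the enantiomer of TRIP that gives the (S)-carbinol in step 3 is fixed by the first run, and prostanoid numbering is used in the text (C1 ester carbon, C7 acetoxy carbon, C8 and C12 the ring carbons bearing the upper chain and the hydroxyl).

**Retrosynthetic overview**
- Target ⇒ diol (acetylation of the secondary C7–OH only) ⇒ C7–C8 aldol between the dianion of (S)-4-hydroxy-2-iodo-4-[(Z)-oct-2-enyl]cyclopent-2-enone and methyl (Z)-7-oxohept-5-enoate; C8 and C7 are relayed from C12.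
- Iodoenone ⇒ enone (α-iodination) ⇒ (S)-α′-hydroxy vinylogous ester (Stork–Danheiser carbonyl transposition).
- Key disconnection: the C12–O bond, made by an enantioconvergent, phosphoric-acid enol-catalysed α′-hydroxylation of racemic 5-octenyl-3-ethoxycyclopentenone with nitrosobenzene; this is the only step that sets absolute configuration.
- Racemic vinylogous ester ⇒ 3-ethoxycyclopent-2-en-1-one + (Z)-1-bromooct-2-ene; Z-enal ⇒ methyl hex-5-enoate + (Z)-but-2-ene-1,4-diol (Z-selective cross-metathesis, oxidation).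
- Rings: the single carbocycle is bought as 3-ethoxycyclopent-2-en-1-one and kept intact; no ring is formed or opened.

**Forward route**

Step 1
Reactants: 1 (Z)-oct-2-en-1-ol
Product: 2 (Z)-1-bromooct-2-ene
Conditions: CBr4 (1.1 equiv), PPh3 (1.15 equiv), CH2Cl2, 0 °C
Reagents that add atoms: carbon tetrabromide, BrC(Br)(Br)Br
Why: Appel bromination, in which bromide displaces the alkoxyphosphonium group by SN2 at the primary allylic carbon so the Z alkene is kept and no stereocentre is involved.

Step 2
Reactants: 3 3-ethoxycyclopent-2-en-1-one; 2 (Z)-1-bromooct-2-ene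
Product: 5 rac-3-ethoxy-5-[(Z)-oct-2-en-1-yl]cyclopent-2-en-1-one, via lithium enolate 4 (not isolated)
Conditions: LiN(iPr)2 (1.1 equiv), THF, −78 °C, 30 min; then 2 (1.2 equiv), −78 → −20 °C
Reagents that add atoms: none
Why: Stork–Danheiser-type kinetic α′-alkylation of a vinylogous ester, the C5 enolate displacing the primary allylic bromide by SN2 with the Z alkene intact; the new stereocentre is left racemic because step 3 erases and resets it.

Step 3
Reactants: 5 rac-3-ethoxy-5-[(Z)-oct-2-en-1-yl]cyclopent-2-en-1-one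
Product: 8 (S)-3-ethoxy-5-hydroxy-5-[(Z)-oct-2-en-1-yl]cyclopent-2-en-1-one, via dienol 6 (not isolated), via aminooxy ketone 7 (not isolated)
Conditions: 3,3′-bis(2,4,6-triisopropylphenyl)-1,1′-binaphthalene-2,2′-diyl hydrogen phosphate [TRIP] (10 mol %; the antipode that gives the (S)-carbinol), PhNO (2.5 equiv), AcOH (1 equiv), toluene, 4 Å MS, 10 °C
Reagents that add atoms: nitrosobenzene, O=Nc1ccccc1
Why: Proposed new method: the phosphoric acid protonates the strongly basic vinylogous-ester carbonyl and its phosphoryl oxygen removes the α′ proton, so both enantiomers of 5 converge on the achiral, alkyl-substituted cyclopentadienol 6 (the more substituted and more stable dienol), whose terminal carbon C5 is then attacked by the oxygen of nitrosobenzene on one face inside the hydrogen-bonded chiral ion pair (O-selective nitroso aldol giving 7 and the C12–O bond), after which a second nitrosobenzene cleaves the N–O bond to release 8 and azoxybenzene; the closest known reaction type is chiral-phosphoric-acid enol catalysis for α-hydroxylation of α-branched cyclic ketones with nitrosobenzene, which has not been shown for the α′ position of a vinylogous ester.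

Step 4
Reactants: 8 (S)-3-ethoxy-5-hydroxy-5-[(Z)-oct-2-en-1-yl]cyclopent-2-en-1-one
Product: 10 (S)-4-hydroxy-4-[(Z)-oct-2-en-1-yl]cyclopent-2-en-1-one, via diol 9 (not isolated)
Conditions: iBu2AlH (2.5 equiv), CH2Cl2, −78 → 0 °C; then 1 M HCl, THF, 0 °C → rt
Reagents that add atoms: water, O
Why: Stork–Danheiser carbonyl transposition, in which 1,2-hydride addition gives allylic alcohol 9 and acid hydrolysis of its enol ether (water in at the ethoxy carbon, ethanol and then water out) unveils the enone while the tertiary carbinol is untouched and keeps its configuration.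

Step 5
Reactants: 10 (S)-4-hydroxy-4-[(Z)-oct-2-en-1-yl]cyclopent-2-en-1-one
Product: 11 (S)-4-hydroxy-2-iodo-4-[(Z)-oct-2-en-1-yl]cyclopent-2-en-1-one
Conditions: I2 (1.5 equiv), pyridine/CH2Cl2 (1:1), 0 °C → rt, dark
Reagents that add atoms: iodine, II
Why: Johnson α-iodination of an enone (pyridine conjugate addition, iodination of the enolate, elimination), known for 4,4-disubstituted cyclopentenones and compatible in the dark with the free tertiary alcohol and the isolated Z alkene; no stereocentre is touched.

Step 6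
Reactants: 12 methyl hex-5-enoate; 13 (Z)-but-2-ene-1,4-diol
Product: 14 methyl (Z)-7-hydroxyhept-5-enoate
Conditions: 13 (3 equiv), Ru(NO3)(=CH-C6H4-2-OiPr)(C22H29N2) [C32H41N3O4Ru; C22H29N2 = C,C-chelating 1-(adamantan-1-yl)-3-mesitylimidazolidin-2-ylidene] (2 mol %), THF, 35 °C
Reagents that add atoms: none
Why: Z-selective olefin cross-metathesis, the cyclometalated ruthenium catalyst allowing only syn-substituted metallacyclobutanes so that the new disubstituted alkene is formed Z under kinetic control.

Step 7
Reactants: 14 methyl (Z)-7-hydroxyhept-5-enoate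
Product: 15 methyl (Z)-7-oxohept-5-enoate
Conditions: Dess–Martin periodinane (1.2 equiv), pyridine, CH2Cl2, 0 °C; used at once
Reagents that add atoms: none
Why: Dess–Martin oxidation of an allylic alcohol, fast at 0 °C under pyridine buffering so the Z-enal is formed without acid- or base-induced Z to E isomerisation.

Step 8
Reactants: 11 (S)-4-hydroxy-2-iodo-4-[(Z)-oct-2-en-1-yl]cyclopent-2-en-1-one; 15 methyl (Z)-7-oxohept-5-enoate
Product: 18 methyl (5Z,7S)-7-hydroxy-7-[(1R,5S)-5-hydroxy-3-iodo-5-[(Z)-oct-2-en-1-yl]-2-oxocyclopent-3-en-1-yl]hept-5-enoate, via dilithium enolate 16 (not isolated), via dilithium aldolate 17 (not isolated)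
Conditions: LiN(iPr)2 (2.1 equiv), THF, −78 °C; then 15 (1.1 equiv), −78 °C, 20 min; AcOH, −78 °C
Reagents that add atoms: none
Why: Directed aldol addition through a Zimmerman–Traxler chair, in which lithium bridged between the C12 alkoxide and the enolate oxygen of 16 delivers the aldehyde to C8 on the alkoxide face, anti to the octenyl chain (Fráter–Seebach-type chelate control, giving 8R), and the ring-locked E-enolate with the alkenyl group equatorial gives the anti aldol (7S).

Step 9
Reactants: 18 methyl (5Z,7S)-7-hydroxy-7-[(1R,5S)-5-hydroxy-3-iodo-5-[(Z)-oct-2-en-1-yl]-2-oxocyclopent-3-en-1-yl]hept-5-enoate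
Product: 19 methyl (5Z,7S)-7-acetoxy-7-[(1R,5S)-5-hydroxy-3-iodo-5-[(Z)-oct-2-en-1-yl]-2-oxocyclopent-3-en-1-yl]hept-5-enoate (7-acetoxy-7,8-dihydroiodovulone I)
Conditions: AcCl (1.3 equiv), pyridine (3 equiv), CH2Cl2, −40 °C
Reagents that add atoms: acetyl chloride, CC(=O)Cl
Why: Chemoselective O-acylation, the acylpyridinium ion acetylating the secondary allylic alcohol at −40 °C while the hindered tertiary alcohol is inert and the low temperature and weak base disfavour E1cB loss of acetate; no stereocentre is touched.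

**Compound list**

1 | (Z)-oct-2-en-1-ol | CCCCC/C=C\CO | starting material
2 | (Z)-1-bromooct-2-ene | CCCCC/C=C\CBr | intermediate
3 | 3-ethoxycyclopent-2-en-1-one | CCOC1=CC(=O)CC1 | starting material
4 | lithium 4-ethoxycyclopenta-1,4-dien-1-olate (α′-enolate of 3) | [Li+].CCOC1=CC([O-])=CC1 | intermediate
5 | rac-3-ethoxy-5-[(Z)-oct-2-en-1-yl]cyclopent-2-en-1-one | CCCCC/C=C\CC1CC(OCC)=CC1=O | intermediate
6 | 4-ethoxy-2-[(Z)-oct-2-en-1-yl]cyclopenta-1,4-dien-1-ol (α′-dienol of 5) | CCCCC/C=C\CC1=C(O)C=C(OCC)C1 | intermediate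
7 | (S)-3-ethoxy-5-[(Z)-oct-2-en-1-yl]-5-[(phenylamino)oxy]cyclopent-2-en-1-one | CCCCC/C=C\C[C@@]1(ONc2ccccc2)C(=O)C=C(OCC)C1 | intermediate
8 | (S)-3-ethoxy-5-hydroxy-5-[(Z)-oct-2-en-1-yl]cyclopent-2-en-1-one | CCCCC/C=C\C[C@@]1(O)C(=O)C=C(OCC)C1 | intermediate
9 | (1S)-4-ethoxy-1-[(Z)-oct-2-en-1-yl]cyclopent-3-ene-1,2-diol (both C2 epimers) | CCCCC/C=C\C[C@@]1(O)C(O)C=C(OCC)C1 | intermediate
10 | (S)-4-hydroxy-4-[(Z)-oct-2-en-1-yl]cyclopent-2-en-1-one | CCCCC/C=C\C[C@@]1(O)C=CC(=O)C1 | intermediate
11 | (S)-4-hydroxy-2-iodo-4-[(Z)-oct-2-en-1-yl]cyclopent-2-en-1-one | CCCCC/C=C\C[C@@]1(O)C=C(I)C(=O)C1 | intermediate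
12 | methyl hex-5-enoate | C=CCCCC(=O)OC | starting material
13 | (Z)-but-2-ene-1,4-diol | OC/C=C\CO | starting material
14 | methyl (Z)-7-hydroxyhept-5-enoate | OC/C=C\CCCC(=O)OC | intermediate
15 | methyl (Z)-7-oxohept-5-enoate | O=C/C=C\CCCC(=O)OC | intermediate
16 | dilithium alkoxide–enolate of 11 | [Li+].[Li+].CCCCC/C=C\C[C@@]1([O-])C=C(I)C([O-])=C1 | intermediate
17 | dilithium aldolate of 18 | [Li+].[Li+].CCCCC/C=C\C[C@@]1([O-])C=C(I)C(=O)[C@@H]1[C@H](/C=C\CCCC(=O)OC)[O-] | intermediate
18 | methyl (5Z,7S)-7-hydroxy-7-[(1R,5S)-5-hydroxy-3-iodo-5-[(Z)-oct-2-en-1-yl]-2-oxocyclopent-3-en-1-yl]hept-5-enoate | CCCCC/C=C\C[C@@]1(O)C=C(I)C(=O)[C@@H]1[C@H](/C=C\CCCC(=O)OC)O | intermediate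
19 | methyl (5Z,7S)-7-acetoxy-7-[(1R,5S)-5-hydroxy-3-iodo-5-[(Z)-oct-2-en-1-yl]-2-oxocyclopent-3-en-1-yl]hept-5-enoate | CCCCC/C=C\C[C@@]1(O)C=C(I)C(=O)[C@@H]1[C@H](/C=C\CCCC(=O)OC)OC(C)=O | target

**Step count and risks**

Total steps: 9. Longest linear sequence: 7 (steps 1, 2, 3, 4, 5, 8, 9); steps 6 and 7 make the aldehyde branch.

Three steps most likely to fail:

Step 3 (the proposed new reaction). Risks are attack of nitrosobenzene at C2 or C4 of the vinylogous ester instead of C5, N- instead of O-bonding, and modest enantioselectivity. The fallback uses known chemistry, sets out from 5 and comes back at 8. Compound 5 is deprotonated with KN(SiMe3)2 in THF at −78 °C to the potassium enolate F1. F1 is oxidised with (+)-[(8,8-dichlorocamphoryl)sulfonyl]oxaziridine (Davis reagent-controlled enolate hydroxylation; the antipodal reagent if the sense is opposite) and quenched with NH4Cl to give 8. The route then continues unchanged.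

Step 8. Risks are the untested deprotonation of an α-iodoenone that carries a free alkoxide, the C7/C8 selectivity, and Z to E isomerisation of the enal. The fallback sets out from 10 and comes back at 19; it runs the aldol one stage earlier on the iodine-free enone, the enolate type with direct precedent in clavulone-type aldols. LiN(iPr)2 (2.1 equiv) converts 10 into the deiodo dilithium enolate F2. Aldehyde 15 gives the deiodo dilithium aldolate F3, and AcOH quench gives the deiodo diol F4. AcCl and pyridine at −40 °C give the deiodo acetate F5. The iodine is introduced last (I2, pyridine, CH2Cl2, dark) to give 19.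

Step 9. Risks are slow acylation of the hindered carbinol and pyridine-induced loss of acetic acid to the cross-conjugated dienone. The fallback sets out from 11 and comes back at 19; it acetylates at the aldolate stage. Me3SiOSO2CF3 and 2,6-lutidine convert 11 into the tertiary trimethylsilyl ether F6. LiN(iPr)2 (1.05 equiv) gives the silyl lithium enolate F7, and 15 gives the silyl lithium aldolate F8. F8 is trapped in the same flask with Ac2O at −78 °C to give the silyl-protected acetate F9, so there is never a free β-hydroxy ketone and no amine above −78 °C. Aqueous citric acid in THF removes the silyl group to give 19. Facial control in this series rests on sterics instead of chelation and must be checked.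

**Further compounds**

F1 | step 3 | potassium 4-ethoxy-2-[(Z)-oct-2-en-1-yl]cyclopenta-1,4-dien-1-olate | [K+].CCCCC/C=C\CC1=C([O-])C=C(OCC)C1
F2 | step 8 | dilithium alkoxide–enolate of 10 | [Li+].[Li+].CCCCC/C=C\C[C@@]1([O-])C=CC([O-])=C1
F3 | step 8 | dilithium aldolate, 3-deiodo analogue of 17 | [Li+].[Li+].CCCCC/C=C\C[C@@]1([O-])C=CC(=O)[C@@H]1[C@H](/C=C\CCCC(=O)OC)[O-]
F4 | step 8 | 3-deiodo analogue of 18 (same spatial arrangement) | CCCCC/C=C\C[C@@]1(O)C=CC(=O)[C@@H]1[C@H](/C=C\CCCC(=O)OC)O
F5 | step 8 | 3-deiodo analogue of 19 (same spatial arrangement) | CCCCC/C=C\C[C@@]1(O)C=CC(=O)[C@@H]1[C@H](/C=C\CCCC(=O)OC)OC(C)=O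
F6 | step 9 | tertiary trimethylsilyl ether of 11 | CCCCC/C=C\C[C@@]1(O[Si](C)(C)C)C=C(I)C(=O)C1
F7 | step 9 | lithium enolate of F6 | [Li+].CCCCC/C=C\C[C@@]1(O[Si](C)(C)C)C=C(I)C([O-])=C1
F8 | step 9 | lithium aldolate from F7 and 15 | [Li+].CCCCC/C=C\C[C@@]1(O[Si](C)(C)C)C=C(I)C(=O)[C@@H]1[C@H](/C=C\CCCC(=O)OC)[O-]
F9 | step 9 | tertiary trimethylsilyl ether of 19 | CCCCC/C=C\C[C@@]1(O[Si](C)(C)C)C=C(I)C(=O)[C@@H]1[C@H](/C=C\CCCC(=O)OC)OC(C)=O
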